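## Structural features

The target is pentacyclic: an upper 2-phenyl-2,3-dihydrochromene whose carbocycle is a cross-conjugated cyclohexadienone (C5=O between C4=C4a and the C6=C7–OMe vinylogous ester), and a lower (2''S,4''R)-7'',8''-dimethoxyflavan-4''-ol. The two units are joined twice, by the C8–C6'' bond and by the C8a–O–C5'' ether, so a dihydrofuran is fused to the lower arene and shares the C8–C8a bond with the carbocycle; C8a is also the ketal carbon of the dihydropyran (O1) and the neighbour of C4a. C8 (OMe, aryl, C7, C8a) and C8a (two oxygens, C8, C4a) are contiguous, fully substituted stereocentres. Read from the SMILES, the configuration is 2S,8S,8aS,2''S,4''R: a cis ring fusion (C7 and C4a on one face, O1 and the C8 methoxy on the other) and, on the dihydropyran, phenyl equatorial with the aryloxy oxygen axial. In the lower unit phenyl and hydroxyl are 2,4-trans, the hydroxyl next to the peri oxygen on C5''. The C4'' carbinol is benzylic to a ring with oxygen donors at both ortho positions and the para position and ionises with acid; the β-methoxy dienone is sensitive to base and nucleophiles; the ketal is safe only because C4a has no hydrogen, so the aryloxy group cannot leave by retro-addition. The real difficulty is the pair C8/C8a, two adjacent quaternary centres in a dearomatised, oxygen-rich ring, set relative to the distant C2. The key step uses the fact that C8=C8a is the C3=C2 bond of a benzofuran and that C7=C6–C5=C4a is the diene of a 2-pyrone hung from O1 through C2, C3 and C4.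

## Logic of the disconnections

32 ⇒ 31. The O–Si bond at C4'' is cut. The carbinol is the most acid-labile site and stays masked through cycloaddition and oxidation. No skeletal gain. The forward step must run near neutral pH.

31 ⇒ 30. The C4=C4a π bond and the C5 carbonyl are traded for a C5 silyl dienol ether with C4H2. This is the diene that a pyrone cycloaddition with CO2 loss leaves behind, and a silyl group at C5 keeps that oxygen distinct from the C7 methoxy. The dienone is never exposed to the cycloaddition. The forward oxidation must dehydrogenate towards C4 only, which is assured because C8a has no hydrogen.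

30 ⇒ 28 (through 29). C7–C8 and C4a–C8a are cut and CO2 is re-inserted between C7 and C4a. Both quaternary centres, the carbocycle and the dihydropyran disappear; what remains are two flat heteroaromatic rings linked by one ether with one stereocentre. The forward step needs two electron-rich partners to react below the decomposition temperature, and C2 must select one face of the benzofuran.

28 ⇒ 26. The O–CH3 bond at C8 is cut. The acid-labile 2,3-dialkoxybenzofuran is then made only one step before use, from a stable ketone. The forward step must methylate the enolate at oxygen, cold enough that the enolate carbon does not attack the pyrone.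

26 ⇒ 14 + 24. The C8a–O1 bond is cut. The union is convergent, and the carbinol oxygen of 24 is the nucleophile, so the C–O bond at C2 is never broken and the centre that later controls the key step cannot erode. The forward step needs an electrophilic C8a (bromide 25) and near-neutral conditions that the silyloxy pyrone tolerates.

14 ⇒ 13 ⇒ 12. The aryl–acyl bond C6''–C8 is cut, then C6''–Br. The side chain on the C5'' oxygen delivers the acyl carbon intramolecularly, and C6'' is the only free ring position, so regiochemistry is not in question. The forward step needs halogen–lithium exchange to be faster than attack on the amide.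

12 ⇒ 11 ⇒ 10 ⇒ 9 ⇒ 8. The O–Si bond is cut, then the C4''–O bond (made with inversion in 10), then C4''–H. Hydride reduction of 8 can be relied on only for the 2,4-cis alcohol, so the trans carbinol is reached by inversion. The demand is inversion without elimination across C3''–C4''.

8 ⇒ 6 + 7; 6 ⇒ 4 + 5; 4 ⇒ 3; 3 ⇒ 1 (through 2). Cut are C2''–phenyl, the O–CH2 bond on the C5'' oxygen, the peri O–CH3 bond, and O1''–C2''/C2''–C3''. The conjugate addition sets C2'' under catalyst control, and chelation picks out the peri methoxy group. In 1 the only hydroxyl lies next to a methoxy group, so ring closure can give only the 7,8-dimethoxy pattern with C6'' free. The demand is an enantioselective addition to an electron-rich chromone.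

24 ⇒ 23 ⇒ 22 ⇒ 21 ⇒ 20 ⇒ 19 ⇒ 16 + 17; 16 ⇒ 15. Cut are the alkyl O–Si bond, the enol O–Si bond (pyrone back to pyrandione), the lactone back to the lactol, the pyranone back to a furfuryl alcohol, the C–OMe bond on the furan, and the C–C bond between the carbinol carbon and the chain. Oxidative furan ring expansion gives the 2,5-dioxygenated pyran, and only a 4-methoxy group on the furan places the methoxy at C3 of the pyrone (the later C7). The pieces 15 and 17 are simple, and 15 brings the C2 stereocentre. The demand is that the benzylic silyl ether survives the copper-mediated methoxylation.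

## Other disconnections considered

Alternative 1: The two C8a–O bonds are cut first, the carbocycle last. In the forward step mild acid removes a triethylsilyl group and the C5'' phenol and the C2 hydroxyl close onto the C8a carbonyl to give the spiroketal benzofuran-3-one ester A1.
- In favour: ketalisation is a known, thermodynamically controlled reaction, and the anomeric effect with an equatorial phenyl favours the required C2/C8a relation. C4=C4a is already in place, so no later oxidation is needed. On the control of C8a and on the oxidation level at C4 this plan is equal or better.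
- Against: acid is used on a molecule with the ionisable C4'' silyloxy group. C8 is still a ketone in A1, so the quaternary C8 must be made late by adding carbon to a hindered carbonyl beside the spiroketal, with facial control only from that ketal. The ring must then be closed onto the ester with the C7–OMe/C5=O pattern the right way round.
- Comparison: the chosen plan makes C8 and C8a in one event with the fusion guaranteed; Alternative 1 separates them and needs at least four further steps after A1, against two.

Alternative 2: Both C2–phenyl bonds are cut. In the forward step Pd(OCOCF3)2 with a chiral tert-butyl pyridine-oxazoline ligand adds 7 to both enones of a biaryl bis-chromone to give the bis-flavanone A2.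
- In favour: the reaction type is known (the same as step 4 here) and one catalytic operation sets C2 and C2''. On those two centres it is more economical than the chosen plan, which uses a catalyst for one and a purchased chiral alcohol for the other.
- Against: the tetra-ortho-substituted biaryl must be made first, and its enones are deactivated and flanked by the other aryl ring. A2 contains neither quaternary centre. Afterwards the two ketones must be told apart (reduction and inversion below, deoxygenation above) and the upper ring dearomatised with methoxide delivered to C8 and the phenol to C8a, with no element that relates the new face to the remote C2. The ketal is also reversible until C4=C4a exists.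
- Comparison: the key step itself is safer than the chosen one, but the difficulty is moved downstream, and the sequence after A2 is long (at least seven steps).

Alternative 3: The aryl ether O–C5'', the C6''–C8 bond and the C8 O–CH3 bond are cut. In the forward step fluoride triggers aryne formation at C5''–C6'', the C8a hemiketal oxygen adds at C5'', the aryl anion closes on the C8 carbonyl and the alkoxide is methylated, giving A3, the same compound as 31.
- In favour: it is the most convergent plan. The complete upper unit, with C4=C4a and C5=O in place, is joined in one operation, and the C7'' methoxy group should direct the oxygen nucleophile to C5''. A3 is one step from 32, so after the key step it is shorter than the chosen plan by the oxidation step.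
- Against: the nucleophile is a tertiary hemiketal oxygen in equilibrium with the ring-opened hydroxy dione. The upper unit is exposed to fluoride and alkoxide, and the aryne can also react with the dienone. The face at C8 depends on the hemiketal configuration. The ortho-silyl triflate of a hexasubstituted arene carrying the labile C4'' silyl ether is long to make. The reaction type is not established for hemiketals.
- Comparison: both plans rest on an unprecedented step. The chosen one is intramolecular, runs without base or fluoride, and has a stereocontrol element in the tether.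

Key step: step 20

Remarks on the chemistry (assumptions and corrections):
- 1, 5, 7, 15 and 17 are taken as purchasable.
- The (R) enantiomer of the tert-butyl pyridine-oxazoline ligand is taken to give the 2S flavanone, by analogy with the sense of addition to cyclic enones; if the sense is opposite, its mirror image is used.
- A chalcone built on 3,4,5-trimethoxyphenol would close through its only hydroxyl to the 5,6,7-trioxygenated flavanone; the lower unit needs the 5,7,8-pattern with C6'' free, hence 1.
- Ring expansion of an unsubstituted furan gives a pyrone without the C3 oxygen; the methoxy group is therefore put on the furan first (step 13).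
- The ether at C8a is made with the carbinol as nucleophile (step 18) and not by alkylating a lactone enol, which risks C-alkylation and erosion at C2.
- The last step uses buffered fluoride, not an acidic fluoride source, because of the C4'' carbinol.

## Route

Step 1
Reactants: 1 1-(2-hydroxy-3,4,6-trimethoxyphenyl)ethan-1-one
Product: 3 5,7,8-trimethoxy-4H-chromen-4-one, via enaminone 2 (not isolated)
Conditions: Me2NCH(OMe)2, PhMe, 100 °C; then conc. HCl, CH2Cl2, 23 °C
Reagents that add atoms: N,N-dimethylformamide dimethyl acetal, COC(OC)N(C)C
Why: Enaminone formation at the methyl ketone, then acid-induced addition–elimination of the ortho phenol (enaminone route to chromones); the hydroxyl of 1 lies next to a methoxy group, so only the 5,7,8-pattern can form.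

Step 2
Reactants: 3 5,7,8-trimethoxy-4H-chromen-4-one
Product: 4 5-hydroxy-7,8-dimethoxy-4H-chromen-4-one
Conditions: BCl3, CH2Cl2, −78 → 0 °C; aq. NaHCO3
Reagents that add atoms: none
Why: Lewis-acid demethylation directed by chelation of boron between the C4 carbonyl and the peri methoxy oxygen; the 7- and 8-methoxy groups lack this assistance.

Step 3
Reactants: 4 5-hydroxy-7,8-dimethoxy-4H-chromen-4-one; 5 2-chloro-N-methoxy-N-methylacetamide
Product: 6 2-[(7,8-dimethoxy-4-oxo-4H-chromen-5-yl)oxy]-N-methoxy-N-methylacetamide
Conditions: K2CO3, NaI (cat.), DMF, 60 °C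
Reagents that add atoms: none
Why: Williamson etherification of the phenol; the side chain masks the C5'' oxygen for the next six steps and carries the two carbons that become C8a and C8, so no free phenol ever stands beside the C4'' oxygen.

Step 4
Reactants: 6 chromone amide ether; 7 phenylboronic acid
Product: 8 2-{[(2S)-7,8-dimethoxy-4-oxo-2-phenylchroman-5-yl]oxy}-N-methoxy-N-methylacetamide
Conditions: Pd(OCOCF3)2 (5 mol%), (R)-t-BuPyOx (6 mol%), NH4PF6, H2O, ClCH2CH2Cl, 60 °C
Reagents that add atoms: none
Why: Asymmetric conjugate addition of an arylpalladium species (divalent palladium, pyridine-oxazoline ligand) to a chromone, a known route to flavanones; the ligand blocks one face of C2=C3 and sets C2'' as S.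

Step 5
Reactants: 8 (2S)-flavanone amide ether
Product: 9 2-{[(2S,4S)-4-hydroxy-7,8-dimethoxy-2-phenylchroman-5-yl]oxy}-N-methoxy-N-methylacetamide
Conditions: NaBH4, MeOH/THF, 0 °C
Reagents that add atoms: none
Why: Hydride reduction from the axial direction of the half-chair with phenyl equatorial should give the 2,4-cis alcohol (substrate control, C4'' set as S); the Weinreb amide is inert to NaBH4.

Step 6
Reactants: 9 (2S,4S)-alcohol
Product: 10 (2S,4R)-7,8-dimethoxy-5-{2-[methoxy(methyl)amino]-2-oxoethoxy}-2-phenylchroman-4-yl 4-nitrobenzoate
Conditions: 4-O2NC6H4CO2H, PPh3, DIAD, THF, 0 → 23 °C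
Reagents that add atoms: 4-nitrobenzoic acid, OC(=O)c1ccc(cc1)[N+](=O)[O-]
Why: Mitsunobu esterification with inversion sets C4'' as R; should the electron-rich benzylic centre react with cationic character, axial capture leads to the same 2,4-trans ester, which also relieves peri strain with the C5'' oxygen.

Step 7
Reactants: 10 (2S,4R)-4-nitrobenzoate
Product: 11 2-{[(2S,4R)-4-hydroxy-7,8-dimethoxy-2-phenylchroman-5-yl]oxy}-N-methoxy-N-methylacetamide
Conditions: K2CO3, MeOH/THF, 23 °C
Reagents that add atoms: none
Why: Methanolysis of the activated ester (transesterification); the amide and both stereocentres are untouched.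

Step 8
Reactants: 11 (2S,4R)-alcohol
Product: 12 2-{[(2S,4R)-4-[(tert-butyldimethylsilyl)oxy]-7,8-dimethoxy-2-phenylchroman-5-yl]oxy}-N-methoxy-N-methylacetamide
Conditions: t-BuMe2SiOSO2CF3, 2,6-lutidine, CH2Cl2, −78 °C
Reagents that add atoms: tert-butyldimethylsilyl trifluoromethanesulfonate, CC(C)(C)[Si](C)(C)OS(=O)(=O)C(F)(F)F
Why: Silylation of the hindered pseudo-axial carbinol with the silyl triflate; excess base keeps the benzylic C–O bond from ionising.

Step 9
Reactants: 12 silyl ether
Product: 13 2-{[(2S,4R)-6-bromo-4-[(tert-butyldimethylsilyl)oxy]-7,8-dimethoxy-2-phenylchroman-5-yl]oxy}-N-methoxy-N-methylacetamide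
Conditions: NBS, NaHCO3, MeCN, 0 °C
Reagents that add atoms: N-bromosuccinimide, O=C1CCC(=O)N1Br
Why: Electrophilic aromatic bromination; C6'' is the only unsubstituted ring position and lies between two oxygen-bearing carbons.

Step 10
Reactants: 13 aryl bromide
Product: 14 lower-unit benzofuran-3(2H)-one (furanone fused across C5''–C6''; 2''S,4''R)
Conditions: t-BuLi (2.1 equiv), THF, −78 °C; aq. NH4Cl
Reagents that add atoms: none
Why: Parham cyclisation: bromine–lithium exchange outruns attack on the amide, and the aryllithium closes the five-membered ring on the Weinreb amide (5-exo-trig), whose chelated adduct releases the ketone only on work-up.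

Step 11
Reactants: 15 (1S)-3-chloro-1-phenylpropan-1-ol
Product: 16 tert-butyl[(1S)-3-chloro-1-phenylpropoxy]dimethylsilane
Conditions: t-BuMe2SiCl, imidazole, DMF, 23 °C
Reagents that add atoms: tert-butyldimethylsilyl chloride, CC(C)(C)[Si](C)(C)Cl
Why: Standard silylation; the purchased (S) centre later becomes C2.

Step 12
Reactants: 16 silyl ether of the chloro alcohol; 17 4-bromofuran-2-carbaldehyde
Product: 19 (4S)-1-(4-bromofuran-2-yl)-4-[(tert-butyldimethylsilyl)oxy]-4-phenylbutan-1-ol, via Grignard reagent 18 (not isolated)
Conditions: Mg, BrCH2CH2Br (cat.), THF, 60 °C; then 17, −20 → 23 °C; aq. NH4Cl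
Reagents that add atoms: none
Why: Grignard formation from the primary chloride and addition to the aldehyde; the new carbinol centre is of no consequence because it becomes sp2 in step 16.

Step 13
Reactants: 19 bromofuryl carbinol
Product: 20 (4S)-4-[(tert-butyldimethylsilyl)oxy]-1-(4-methoxyfuran-2-yl)-4-phenylbutan-1-ol
Conditions: NaOMe, CuBr (10 mol%), MeOH/NMP, 100 °C
Reagents that add atoms: sodium methoxide, C[O-].[Na+]
Why: Copper-catalysed Ullmann-type methoxylation of the heteroaryl bromide; it places the oxygen that becomes the C7 methoxy group.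

Step 14
Reactants: 20 methoxyfuryl carbinol
Product: 21 2-{(3S)-3-[(tert-butyldimethylsilyl)oxy]-3-phenylpropyl}-6-hydroxy-5-methoxy-2H-pyran-3(6H)-one
Conditions: NBS, NaHCO3, NaOAc, THF/H2O, 0 °C
Reagents that add atoms: water, O
Why: Achmatowicz rearrangement: oxidative opening of the furan to the ene-dione and closure of the carbinol oxygen onto the aldehyde; the furan methoxy group ends up β to the ketone.

Step 15
Reactants: 21 pyranone lactol
Product: 22 6-{(3S)-3-[(tert-butyldimethylsilyl)oxy]-3-phenylpropyl}-3-methoxy-2H-pyran-2,5(6H)-dione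
Conditions: PhI(OAc)2, TEMPO (10 mol%), NaHCO3, CH2Cl2, 23 °C
Reagents that add atoms: none
Why: Oxoammonium-mediated oxidation of the lactol to the lactone under buffered conditions that leave the vinylogous ester alone.

Step 16
Reactants: 22 pyrandione
Product: 23 6-{(3S)-3-[(tert-butyldimethylsilyl)oxy]-3-phenylpropyl}-3-methoxy-5-[(triisopropylsilyl)oxy]-2H-pyran-2-one
Conditions: i-Pr3SiOSO2CF3, Et3N, CH2Cl2, 0 °C
Reagents that add atoms: triisopropylsilyl trifluoromethanesulfonate, CC(C)[Si](C(C)C)(C(C)C)OS(=O)(=O)C(F)(F)F
Why: Soft enolisation of the C5 ketone towards C6 (the only enolisable position) and O-silylation, driven by formation of the aromatic 2-pyrone.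

Step 17
Reactants: 23 bis-silylated pyrone
Product: 24 6-[(3S)-3-hydroxy-3-phenylpropyl]-3-methoxy-5-[(triisopropylsilyl)oxy]-2H-pyran-2-one
Conditions: camphorsulfonic acid (cat.), MeOH/CH2Cl2, 0 → 23 °C
Reagents that add atoms: none
Why: Acid-catalysed methanolysis removes the alkyl silyl ether, whereas the hindered aryl-type triisopropylsilyl ether on the pyrone is far slower under acid.

Step 18
Reactants: 14 lower-unit benzofuran-3(2H)-one; 24 pyrone alcohol
Product: 26 acetal of 14 and 24 at the later C8a, via bromo ketone 25 (not isolated)
Conditions: PhNMe3Br3, 2,6-di-tert-butyl-4-methylpyridine, THF, 0 °C; filter, concentrate; then 24, Ag2CO3, AgOSO2CF3 (cat.), 4 Å MS, CH2Cl2, −20 → 0 °C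
Reagents that add atoms: none
Why: α-Bromination of the ketone through its enol, then Koenigs–Knorr-type displacement of the bromide (α to the ring oxygen and the carbonyl, as in an ulosyl bromide) by the alcohol with silver assistance; the C–O bond at the carbinol is not broken, so the later C2 stays S, and the acetal carbon may form as a mixture because it becomes sp2 next.

Step 19
Reactants: 26 acetal ketone
Product: 28 2-alkoxy-3-methoxybenzofuran (Diels–Alder precursor), via potassium enolate 27 (not isolated)
Conditions: KN(SiMe3)2, THF, −78 °C; then MeOSO2CF3, −78 → −40 °C; Et3N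
Reagents that add atoms: methyl trifluoromethanesulfonate, COS(=O)(=O)C(F)(F)F
Why: Deprotonation gives the aromatic 3-oxidobenzofuran and the hard methylating agent reacts at oxygen (O-alkylation of a benzofuran-3(2H)-one enolate); the low temperature keeps the enolate carbon from adding to the pyrone.

Step 20
Reactants: 28 2-alkoxy-3-methoxybenzofuran with tethered pyrone
Product: 30 pentacyclic C5 triisopropylsilyl dienol ether, via bridged lactone 29 (not isolated)
Conditions: PhMe (0.005 M), N,O-bis(trimethylsilyl)acetamide, BHT (cat.), 130 °C, sealed tube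
Reagents that add atoms: none
Why: Proposed new method: the pyrone diene (C7=C6–C5=C4a) adds across the C8=C8a bond of the 2,3-dialkoxybenzofuran in an intramolecular [4+2] cycloaddition to the bridged lactone 29, which loses CO2 by retro-[4+2] to leave the silyl dienol ether 30; the closest known reactions are intramolecular Diels–Alder reactions of 2-pyrones with CO2 extrusion and dearomative [4+2] additions across C2=C3 of benzofurans and indoles, which have not been combined on a ketene-acetal-type benzofuran. The carbocycle (C4a, C5, C6, C7, C8, C8a) closes as the cycloadduct ring, and the dihydropyran (O1, C2, C3, C4, C4a, C8a) as the tether ring through a chair-like six-membered array. Suprafacial addition to one face of the planar benzofuran fixes C8 and C8a cis, with C7 and C4a on one face and O1 and the C8 methoxy on the other. The face is chosen by the (S) centre at C2: the ring fusion forces the aryloxy oxygen axial and C8 equatorial on the forming oxane, and the chair with phenyl equatorial is then the one that leads to 8S,8aS. Endo or exo orientation of the lactone bridge does not matter, since C4a and C7 become sp2 when CO2 leaves. Because C8 and C8a are quaternary the diene cannot aromatise and is kept as the silyl dienol ether. Both partners are electron-rich and the tether pairs the acetal carbon C8a with the silyloxy-activated terminus C4a, so forcing conditions are expected. The reserve within the same disconnection is one-electron oxidation of the benzofuran with (4-BrC6H4)3N SbCl6 and 2,6-di-tert-butylpyridine at low temperature, where this pairing is polarity-matched, followed by warming to expel CO2.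

Step 21
Reactants: 30 pentacyclic silyl dienol ether
Product: 31 4''-O-tert-butyldimethylsilyl-6''-demethoxyneocalycopterone
Conditions: Pd(OAc)2 (1.1 equiv), 2,6-di-tert-butylpyridine, MeCN, 23 → 40 °C
Reagents that add atoms: none
Why: Saegusa oxidation: palladation at C4a, the nucleophilic terminus of the 1-methoxy-3-silyloxy diene, loss of the silyl group and β-hydride elimination of a C4 hydrogen (C8a has none) give the C5 ketone with the C4=C4a alkene.

Step 22
Reactants: 31 silyl ether of the target
Product: 32 6''-demethoxyneocalycopterone
Conditions: Bu4NF, AcOH (1:1), THF, 0 → 23 °C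
Reagents that add atoms: none
Why: Fluoride-induced desilylation buffered with acetic acid; acid is avoided because the C4'' carbinol ionises, and unbuffered base because of the β-methoxy dienone.

## Compound list

1 | 1-(2-hydroxy-3,4,6-trimethoxyphenyl)ethan-1-one | CC(=O)c1c(O)c(OC)c(OC)cc1OC | starting material
2 | (E)-3-(dimethylamino)-1-(2-hydroxy-3,4,6-trimethoxyphenyl)prop-2-en-1-one | CN(C)/C=C/C(=O)c1c(O)c(OC)c(OC)cc1OC | intermediate
3 | 5,7,8-trimethoxy-4H-chromen-4-one | O=c1ccoc2c(OC)c(OC)cc(OC)c12 | intermediate
4 | 5-hydroxy-7,8-dimethoxy-4H-chromen-4-one | O=c1ccoc2c(OC)c(OC)cc(O)c12 | intermediate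
5 | 2-chloro-N-methoxy-N-methylacetamide | ClCC(=O)N(C)OC | starting material
6 | 2-[(7,8-dimethoxy-4-oxo-4H-chromen-5-yl)oxy]-N-methoxy-N-methylacetamide | O=c1ccoc2c(OC)c(OC)cc(OCC(=O)N(C)OC)c12 | intermediate
7 | phenylboronic acid | OB(O)c1ccccc1 | starting material
8 | 2-{[(2S)-7,8-dimethoxy-4-oxo-2-phenylchroman-5-yl]oxy}-N-methoxy-N-methylacetamide | O=C1C[C@@H](c2ccccc2)Oc2c(OC)c(OC)cc(OCC(=O)N(C)OC)c12 | intermediate
9 | 2-{[(2S,4S)-4-hydroxy-7,8-dimethoxy-2-phenylchroman-5-yl]oxy}-N-methoxy-N-methylacetamide (2,4-cis) | O[C@H]1C[C@@H](c2ccccc2)Oc2c(OC)c(OC)cc(OCC(=O)N(C)OC)c12 | intermediate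
10 | (2S,4R)-7,8-dimethoxy-5-{2-[methoxy(methyl)amino]-2-oxoethoxy}-2-phenylchroman-4-yl 4-nitrobenzoate (2,4-trans) | O=C(O[C@@H]1C[C@@H](c2ccccc2)Oc2c(OC)c(OC)cc(OCC(=O)N(C)OC)c12)c1ccc(cc1)[N+](=O)[O-] | intermediate
11 | 2-{[(2S,4R)-4-hydroxy-7,8-dimethoxy-2-phenylchroman-5-yl]oxy}-N-methoxy-N-methylacetamide (2,4-trans) | O[C@@H]1C[C@@H](c2ccccc2)Oc2c(OC)c(OC)cc(OCC(=O)N(C)OC)c12 | intermediate
12 | 2-{[(2S,4R)-4-[(tert-butyldimethylsilyl)oxy]-7,8-dimethoxy-2-phenylchroman-5-yl]oxy}-N-methoxy-N-methylacetamide | CC(C)(C)[Si](C)(C)O[C@@H]1C[C@@H](c2ccccc2)Oc2c(OC)c(OC)cc(OCC(=O)N(C)OC)c12 | intermediate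
13 | 2-{[(2S,4R)-6-bromo-4-[(tert-butyldimethylsilyl)oxy]-7,8-dimethoxy-2-phenylchroman-5-yl]oxy}-N-methoxy-N-methylacetamide | CC(C)(C)[Si](C)(C)O[C@@H]1C[C@@H](c2ccccc2)Oc2c(OC)c(OC)c(Br)c(OCC(=O)N(C)OC)c12 | intermediate
14 | lower-unit benzofuran-3(2H)-one: (2''S,4''R)-4''-(tert-butyldimethylsilyloxy)-7'',8''-dimethoxy-2''-phenylchroman with a furan-3(2H)-one fused across C5''–C6'' (ring O on C5'', C=O on C6'', CH2 between) | CC(C)(C)[Si](C)(C)O[C@@H]1C[C@@H](c2ccccc2)Oc2c(OC)c(OC)c3C(=O)COc3c12 | intermediate
15 | (1S)-3-chloro-1-phenylpropan-1-ol | O[C@H](c1ccccc1)CCCl | starting material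
16 | tert-butyl[(1S)-3-chloro-1-phenylpropoxy]dimethylsilane | CC(C)(C)[Si](C)(C)O[C@H](c1ccccc1)CCCl | intermediate
17 | 4-bromofuran-2-carbaldehyde | O=Cc1cc(Br)co1 | starting material
18 | {(3S)-3-[(tert-butyldimethylsilyl)oxy]-3-phenylpropyl}magnesium chloride | CC(C)(C)[Si](C)(C)O[C@H](c1ccccc1)CC[Mg]Cl | intermediate
19 | (4S)-1-(4-bromofuran-2-yl)-4-[(tert-butyldimethylsilyl)oxy]-4-phenylbutan-1-ol (both C1 epimers) | OC(CC[C@H](O[Si](C)(C)C(C)(C)C)c1ccccc1)c1cc(Br)co1 | intermediate
20 | (4S)-4-[(tert-butyldimethylsilyl)oxy]-1-(4-methoxyfuran-2-yl)-4-phenylbutan-1-ol (both C1 epimers) | OC(CC[C@H](O[Si](C)(C)C(C)(C)C)c1ccccc1)c1cc(OC)co1 | intermediate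
21 | 2-{(3S)-3-[(tert-butyldimethylsilyl)oxy]-3-phenylpropyl}-6-hydroxy-5-methoxy-2H-pyran-3(6H)-one (mixture at C2 and C6) | OC1OC(CC[C@H](O[Si](C)(C)C(C)(C)C)c2ccccc2)C(=O)C=C1OC | intermediate
22 | 6-{(3S)-3-[(tert-butyldimethylsilyl)oxy]-3-phenylpropyl}-3-methoxy-2H-pyran-2,5(6H)-dione (both C6 epimers) | O=C1OC(CC[C@H](O[Si](C)(C)C(C)(C)C)c2ccccc2)C(=O)C=C1OC | intermediate
23 | 6-{(3S)-3-[(tert-butyldimethylsilyl)oxy]-3-phenylpropyl}-3-methoxy-5-[(triisopropylsilyl)oxy]-2H-pyran-2-one | COC1=CC(O[Si](C(C)C)(C(C)C)C(C)C)=C(CC[C@H](O[Si](C)(C)C(C)(C)C)c2ccccc2)OC1=O | intermediate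
24 | 6-[(3S)-3-hydroxy-3-phenylpropyl]-3-methoxy-5-[(triisopropylsilyl)oxy]-2H-pyran-2-one | COC1=CC(O[Si](C(C)C)(C(C)C)C(C)C)=C(CC[C@H](O)c2ccccc2)OC1=O | intermediate
25 | 2-bromo derivative of 14 (bromine on the furanone CH2 carbon, the later C8a; both epimers) | CC(C)(C)[Si](C)(C)O[C@@H]1C[C@@H](c2ccccc2)Oc2c(OC)c(OC)c3C(=O)C(Br)Oc3c12 | intermediate
26 | acetal: 14 carrying on the furanone C2 (later C8a) the (1S)-3-[3-methoxy-2-oxo-5-(triisopropylsilyloxy)-2H-pyran-6-yl]-1-phenylpropoxy group (both epimers at the acetal carbon) | CC(C)(C)[Si](C)(C)O[C@@H]1C[C@@H](c2ccccc2)Oc2c(OC)c(OC)c3C(=O)C(O[C@H](c4ccccc4)CCC4=C(O[Si](C(C)C)(C(C)C)C(C)C)C=C(OC)C(=O)O4)Oc3c12 | intermediate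
27 | potassium enolate of 26 (3-oxidobenzofuran) | [K+].CC(C)(C)[Si](C)(C)O[C@@H]1C[C@@H](c2ccccc2)Oc2c(OC)c(OC)c3c([O-])c(O[C@H](c4ccccc4)CCC4=C(O[Si](C(C)C)(C(C)C)C(C)C)C=C(OC)C(=O)O4)oc3c12 | intermediate
28 | 2-alkoxy-3-methoxybenzofuran (Diels–Alder precursor): (S)-ether of the lower flavan benzofuran with 24; 2S,2''S,4''R | COc1c(O[C@H](c5ccccc5)CCC6=C(O[Si](C(C)C)(C(C)C)C(C)C)C=C(OC)C(=O)O6)oc2c3c(c(OC)c(OC)c21)O[C@H](c4ccccc4)C[C@H]3O[Si](C)(C)C(C)(C)C | intermediate
29 | bridged lactone cycloadduct (2-oxabicyclo[2.2.2]oct-5-en-3-one spanning C4a and C7; orientation of the bridge not defined; 2S,8S,8aS,2''S,4''R) | COC12C=C(O[Si](C(C)C)(C(C)C)C(C)C)C3(CC[C@@H](c4ccccc4)O[C@]35Oc6c7c(c(OC)c(OC)c6[C@]15OC)O[C@H](c6ccccc6)C[C@H]7O[Si](C)(C)C(C)(C)C)OC2=O | intermediate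
30 | pentacyclic C5 triisopropylsilyl dienol ether with 4''-O-tert-butyldimethylsilyl group; 2S,8S,8aS,2''S,4''R | COC1=CC(O[Si](C(C)C)(C(C)C)C(C)C)=C2CC[C@@H](c3ccccc3)O[C@]23Oc2c4c(c(OC)c(OC)c2[C@]13OC)O[C@H](c1ccccc1)C[C@H]4O[Si](C)(C)C(C)(C)C | intermediate
31 | 4''-O-tert-butyldimethylsilyl-6''-demethoxyneocalycopterone | COC1=CC(=O)C2=CC[C@@H](c3ccccc3)O[C@]23Oc2c4c(c(OC)c(OC)c2[C@]13OC)O[C@H](c1ccccc1)C[C@H]4O[Si](C)(C)C(C)(C)C | intermediate
32 | 6''-demethoxyneocalycopterone; 2S,8S,8aS,2''S,4''R | COC1=CC(=O)C2=CC[C@@H](c3ccccc3)O[C@]23Oc2c4c(c(OC)c(OC)c2[C@]13OC)O[C@H](c1ccccc1)C[C@H]4O | target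

## Step count and least certain steps

Total steps: 22. Longest linear sequence: 15 (steps 1–10 and 18–22); the pyrone alcohol 24 takes 7 steps (11–17).

Step 20 (key step).
- What may go wrong: the cycloaddition may fail to set in before the benzylic ketene acetal breaks down thermally (retro-ene loss of the tether or a 1,3-shift of the benzylic group from oxygen to carbon), because both partners are electron-rich. Facial selection by C2 may be incomplete, because the preference rests only on an equatorial phenyl in an early transition state.
- Fallback (known chemistry; sets out from 13, returns at 31): addition of an aryllithium to a quinone replaces the cycloaddition. 13 is reduced with i-Bu2AlH at −78 °C to the aldehyde F1 and methylenated with Ph3P=CH2 to the allyl ether F2. Separately, purchased (2S)-pinostrobin F3 is reduced with NaBH4 to the cis-diol F4 and oxidised with (KSO3)2NO to the hydroxy quinone F5. The aryllithium from F2 (t-BuLi, −78 °C) is added to the lithium alkoxide of F5. Attack is expected at the C8 carbonyl, which, unlike C5, is not a doubly vinylogous ester; MeOSO2CF3 then methylates both alkoxides to give the quinol bis(methyl ether) F6. Pd(PPh3)4 with morpholine removes the allyl group to give the phenol F7. DBU should then bring about conjugate addition of the phenol to C8a and E1cB loss of methanol from C4, which makes the ring closure irreversible and gives 31. Nothing relates the face at C8 to C2 in this sequence, so 31 and its 8R,8aR isomer are to be expected together and must be separated.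

Step 4.
- What may go wrong: low turnover or low enantioselectivity, because the chromone is electron-rich and carries a peri substituent next to the carbonyl.
- Fallback (sets out from 6, returns at 8): racemic conjugate addition of 7 with Pd(OCOCF3)2 and 2,2'-bipyridine gives the racemic flavanone F8. Kinetic resolution by asymmetric transfer hydrogenation with RuCl[(R,R)-TsDPEN](p-cymene) in HCO2H/Et3N should consume the 2R enantiomer as the cis-alcohol F9 and leave 8.

Step 6.
- What may go wrong: ionisation of the activated benzylic oxyphosphonium ion, leading to elimination across C3''–C4'' or incomplete inversion.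
- Fallback (sets out from 8, returns at 11; no new compound, F0): reagent-controlled reduction of 8 with (S)-2-methyl-CBS-oxazaborolidine and BH3·SMe2 at low temperature, aimed directly at the 4''R carbinol against the substrate bias. It bypasses 9 and 10.

Step 18.
- What may go wrong: over-bromination, hydrolysis of the reactive bromide, or slow substitution by the hindered secondary alcohol.
- Fallback (sets out from 14, returns at 26): diazo transfer to 14 (4-acetamidobenzenesulfonyl azide, DBU, MeCN) gives the diazo ketone F10; Rh2(OAc)4-catalysed O–H insertion of the carbenoid into 24 forms the same C8a–O bond under neutral conditions.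

Step 21.
- What may go wrong: slow palladation of the bulky silyl enol ether and competing protodesilylation to the C4a–H ketone, which can lose the aryloxy group by retro-addition.
- Fallback (sets out from 30, returns at 31): PhSeCl at −78 °C converts 30 into the C4a phenylselenyl ketone F11; H2O2 with pyridine gives the selenoxide, whose syn-elimination can involve only a C4 hydrogen.

## Further compounds

F1 | step 20 | 2-{[(2S,4R)-6-bromo-4-[(tert-butyldimethylsilyl)oxy]-7,8-dimethoxy-2-phenylchroman-5-yl]oxy}acetaldehyde | CC(C)(C)[Si](C)(C)O[C@@H]1C[C@@H](c2ccccc2)Oc2c(OC)c(OC)c(Br)c(OCC=O)c12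
F2 | step 20 | {[(2S,4R)-5-(allyloxy)-6-bromo-7,8-dimethoxy-2-phenylchroman-4-yl]oxy}(tert-butyl)dimethylsilane | CC(C)(C)[Si](C)(C)O[C@@H]1C[C@@H](c2ccccc2)Oc2c(OC)c(OC)c(Br)c(OCC=C)c12
F3 | step 20 | (2S)-pinostrobin, (2S)-5-hydroxy-7-methoxy-2-phenylchroman-4-one | O=C1C[C@@H](c2ccccc2)Oc2cc(OC)cc(O)c12
F4 | step 20 | (2S,4S)-7-methoxy-2-phenylchromane-4,5-diol | O[C@H]1C[C@@H](c2ccccc2)Oc2cc(OC)cc(O)c12
F5 | step 20 | (2S,4S)-4-hydroxy-7-methoxy-2-phenyl-3,4-dihydro-2H-chromene-5,8-dione | O[C@H]1C[C@@H](c2ccccc2)OC2=C1C(=O)C=C(OC)C2=O
F6 | step 20 | quinol bis(methyl ether): (2S,4S)-4,7,8-trimethoxy-2-phenyl-8-aryl-3,4-dihydro-2H-chromen-5(8H)-one, aryl = the 5''-allyloxy lower flavan of F2 bonded through C6'' (both C8 epimers) | CO[C@H]1C[C@@H](c2ccccc2)OC2=C1C(=O)C=C(OC)C2(OC)c1c(OCC=C)c2c(c(OC)c1OC)O[C@H](c1ccccc1)C[C@H]2O[Si](C)(C)C(C)(C)C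
F7 | step 20 | free C5'' phenol of F6 (both C8 epimers) | CO[C@H]1C[C@@H](c2ccccc2)OC2=C1C(=O)C=C(OC)C2(OC)c1c(O)c2c(c(OC)c1OC)O[C@H](c1ccccc1)C[C@H]2O[Si](C)(C)C(C)(C)C
F8 | step 4 | racemic 2-[(7,8-dimethoxy-4-oxo-2-phenylchroman-5-yl)oxy]-N-methoxy-N-methylacetamide | O=C1CC(c2ccccc2)Oc2c(OC)c(OC)cc(OCC(=O)N(C)OC)c12
F9 | step 4 | 2-{[(2R,4R)-4-hydroxy-7,8-dimethoxy-2-phenylchroman-5-yl]oxy}-N-methoxy-N-methylacetamide | O[C@@H]1C[C@H](c2ccccc2)Oc2c(OC)c(OC)cc(OCC(=O)N(C)OC)c12
F0 | step 6 | none | none
F10 | step 18 | 2-diazo derivative of 14 (diazo group on the furanone carbon next to the ring oxygen) | CC(C)(C)[Si](C)(C)O[C@@H]1C[C@@H](c2ccccc2)Oc2c(OC)c(OC)c3C(=O)C(=[N+]=[N-])Oc3c12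
F11 | step 21 | C4a phenylselenyl C5 ketone derived from 30 (C4a configuration not defined) | COC1=CC(=O)C2(CC[C@@H](c3ccccc3)O[C@]23Oc2c4c(c(OC)c(OC)c2[C@]13OC)O[C@H](c1ccccc1)C[C@H]4O[Si](C)(C)C(C)(C)C)[Se]c1ccccc1
A1 | alternative 1 | spiroketal benzofuran-3-one ethyl ester | CCOC(=O)C1=CC[C@@H](c2ccccc2)O[C@]13Oc4c5c(c(OC)c(OC)c4C3=O)O[C@H](c6ccccc6)C[C@H]5O[Si](C)(C)C(C)(C)C
A2 | alternative 2 | (2S,2''S)-bis-flavanone with the C8–C6'' biaryl bond | CC(C)(C)[Si](C)(C)Oc1c2c(c(OC)c(OC)c1-c3c(OC)cc(OCc4ccccc4)c5c3O[C@H](c6ccccc6)CC5=O)O[C@H](c7ccccc7)CC2=O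
A3 | alternative 3 | 4''-O-tert-butyldimethylsilyl ether of the target (identical with 31) | COC1=CC(=O)C2=CC[C@@H](c3ccccc3)O[C@]23Oc2c4c(c(OC)c(OC)c2[C@]13OC)O[C@H](c1ccccc1)C[C@H]4O[Si](C)(C)C(C)(C)C
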